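**Retrosynthetic overview**

1. Labels: ring B is the cyclopentane Ca (spiro carbon shared with ring A) – Cb (H, i-Pr) – Cc (H2) – Cd (H2) – Ce (pinane C2); ring A is Ca – Cf (C=O) – Cg (C–Me) = Ch (C–OMe) – Ci (CMe2) – Cj (C=O). In names of the type spiro[pinane-2,1'-cyclopentane] the locants 1', 2', 3', 4', 5' stand for Ce, Ca, Cb, Cc, Cd. The face of ring B on which pinane C1 lies is called the bridgehead face, the face on which pinane C3 lies the methylene face (target: Cj on the bridgehead face; Cf and i-Pr on the methylene face).
2. Feature used: at Ce the bond to Ca points towards the gem-dimethyl bridge and the bond to Cd towards the open side, so Ca stands where the methyl group of cis-pinane stands. A two-carbon arm hydrogenated onto pinane C2 from the open face therefore leaves a tertiary C2–H bond exactly where Cd must be attached, and a carbenoid insertion with retention closes ring B with the correct spiro centre.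
3. Disconnections: Ch–OMe (enol ether); ring A by Claisen (Dieckmann) closure Cg–Cf of a diketo ester built on Ca by two aldol/oxidation cycles; the Cc carbonyl removed via the dithiolane; ring B by dirhodium carbenoid insertion of Cd into Ce–H; the diazo ketone from the Michael adduct of (cis-pinan-2-yl)acetaldehyde and (E)-3-methyl-1-nitrobut-1-ene; the aldehyde from (+)-β-pinene through nopinone.
4. Stereochemical relay: hydrogenation sets Ce; the amine catalyst sets Ca in the Michael step; the Ca ester then places i-Pr at Cb trans to itself by epimerisation next to the new ketone; the i-Pr group finally steers the aldol that makes Ca quaternary.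
5. Ring order: pinane bicycle (from the starting material), ring B (step 10), ring A (step 18).

Key step: step 10

Assumption: (+)-β-pinene is used as the commercial (1R,5R) enantiomer of high enantiomeric purity; "cis-pinan-2-yl" means its 6,6-dimethylbicyclo[3.1.1]heptan-2-yl group with the C2 substituent syn to the gem-dimethyl bridge.

**Route**

Step 1
Reactants: 1 (+)-β-pinene
Product: 3 (−)-nopinone, via β-pinene ozonide 2 (not isolated)
Conditions: O3, CH2Cl2, −78 °C; then Me2S, −78 °C to rt
Reagents that add atoms: ozone [O-][O+]=O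
Why: Ozonolysis (Criegee mechanism) with reductive work-up cleaves only the exocyclic methylidene C=C bond and leaves the two bridgehead stereocentres untouched.

Step 2
Reactants: 3 (−)-nopinone; 4 trimethyl phosphonoacetate
Product: 5 methyl nopinylideneacetate (E/Z mixture)
Conditions: NaH, THF, 0 °C to reflux
Reagents that add atoms: none
Why: Horner–Wadsworth–Emmons olefination installs the two-carbon arm (future Ca and its ester carbon); the alkene geometry is irrelevant because both isomers converge in step 3.

Step 3
Reactants: 5 methyl nopinylideneacetate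
Product: 6 methyl (cis-pinan-2-yl)acetate
Conditions: H2 (3 bar), PtO2, EtOAc, rt
Reagents that add atoms: none
Why: Heterogeneous catalytic hydrogenation should deliver hydrogen from the face away from the gem-dimethyl bridge, so the CH2CO2Me arm ends up syn to the bridge (cis-pinane relationship) and the Ce stereocentre is set.

Step 4
Reactants: 6 methyl (cis-pinan-2-yl)acetate
Product: 7 (cis-pinan-2-yl)acetaldehyde
Conditions: i-Bu2AlH (1.1 equiv), CH2Cl2, −78 °C; MeOH, then aq. KNaC4H4O6 (potassium sodium tartrate)
Reagents that add atoms: none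
Why: Partial ester reduction with i-Bu2AlH at low temperature should stop at the aldehyde oxidation level, the aldehyde being released only on work-up.

Step 5
Reactants: 8 isobutyraldehyde; 9 nitromethane
Product: 12 (E)-3-methyl-1-nitrobut-1-ene, via 3-methyl-1-nitrobutan-2-ol 10 (not isolated), via 3-methyl-1-nitrobutan-2-yl methanesulfonate 11 (not isolated)
Conditions: NaOH (10 mol %), MeOH, 0 °C, then AcOH and evaporation; then MsCl, Et3N, CH2Cl2, 0 °C
Reagents that add atoms: none
Why: Base-catalysed Henry addition followed by mesylation and base-induced β-elimination through the nitronate should give the conjugated nitroalkene in its thermodynamically preferred E geometry.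

Step 6
Reactants: 7 (cis-pinan-2-yl)acetaldehyde; 12 (E)-3-methyl-1-nitrobut-1-ene
Product: 13 (2S,3S)-4-methyl-3-(nitromethyl)-2-(cis-pinan-2-yl)pentanal
Conditions: (R)-2-[diphenyl(trimethylsilyloxy)methyl]pyrrolidine (20 mol %), 4-nitrophenol (20 mol %), toluene, 0 °C to rt
Reagents that add atoms: none
Why: Enamine-catalysed asymmetric Michael addition of an aldehyde to a nitroalkene (diarylprolinol silyl ether catalysis): the (R)-catalyst shields one enamine face so that Ca should form with the (S) configuration under catalyst control (syn adduct), while the Cb configuration is provisional because it is reset in step 11.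

Step 7
Reactants: 13 nitro aldehyde
Product: 15 methyl (2S,3S)-4-methyl-3-(nitromethyl)-2-(cis-pinan-2-yl)pentanoate, via nitro acid 14 (not isolated)
Conditions: NaClO2, NaH2PO4, 2-methylbut-2-ene, t-BuOH–H2O, 0 °C to rt; then Me3SiCHN2, MeOH–toluene, 0 °C
Reagents that add atoms: sodium chlorite [Na+].[O-]Cl=O; trimethylsilyldiazomethane C[Si](C)(C)C=[N+]=[N-]
Why: Pinnick oxidation converts the aldehyde to the acid without enolising Ca, and neutral esterification with trimethylsilyldiazomethane gives the methyl ester that later deactivates Ca–H towards the carbenoid.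

Step 8
Reactants: 15 nitro ester
Product: 16 (2S,3S)-4-methoxy-4-oxo-2-(propan-2-yl)-3-(cis-pinan-2-yl)butanoic acid
Conditions: NaNO2, AcOH, DMSO, 35 °C
Reagents that add atoms: sodium nitrite [Na+].[O-]N=O
Why: Nitrosation of the primary nitroalkane (an oxidative Nef-type conversion through the nitrolic acid, with nitrite as the oxygen source) turns CH2NO2 directly into CO2H and leaves the methyl ester and Ca untouched.

Step 9
Reactants: 16 succinic half ester
Product: 18 methyl (2S,3S)-5-diazo-4-oxo-3-(propan-2-yl)-2-(cis-pinan-2-yl)pentanoate, via acid chloride 17 (not isolated)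
Conditions: (COCl)2, DMF (cat.), CH2Cl2, 0 °C to rt, evaporation; then CH2N2 (3 equiv), Et2O, 0 °C
Reagents that add atoms: diazomethane C=[N+]=[N-]
Why: Acylation of diazomethane by the acid chloride (first stage of the Arndt–Eistert sequence) gives the diazomethyl ketone, a second equivalent of diazomethane taking up the HCl released.

Step 10
Reactants: 18 diazo ketone
Product: 19 methyl 4'-oxo-3'-(propan-2-yl)spiro[pinane-2,1'-cyclopentane]-2'-carboxylate (ester and i-Pr both on the bridgehead face)
Conditions: Rh2(OAc)4 (2 mol %), CH2Cl2, 40 °C, slow addition of 18 (final 0.01 M)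
Reagents that add atoms: none
Why: Rh2(OAc)4 (dirhodium tetraacetate, divalent rhodium) expels dinitrogen from the diazo ketone to give an electrophilic rhodium carbenoid at Cd, which inserts into the tertiary Ce–H bond through a concerted three-centre transition state without a free carbocation, so the cyclobutane is not endangered. The closest known reaction type is the dirhodium-catalysed intramolecular 1,5 C–H insertion of diazomethyl ketones into tertiary C–H bonds to give cyclopentanones. Ring B is closed in the 1,5-insertion mode (five-membered ring through a six-membered, hydrogen-bridged transition state). The new quaternary stereocentre Ce should form with retention, Cd taking the place of the hydrogen on the open face, so its configuration is dictated by the hydrogenation of step 3. The step needs site selectivity for Ce–H, which is the only tertiary C–H within 1,5 reach (the others are isopropyl methyl C–H bonds), whereas Ca–H is deactivated by the ester and would close a four-membered ring, the pinane bridgehead and ring-methylene C–H bonds next to Ce would need 1,6-insertion, and capture by the ester carbonyl oxygen is reversible without a dipolarophile. Slow addition at high dilution should suppress carbenoid dimerisation.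

Step 11
Reactants: 19 keto ester (Ca/Cb cis)
Product: 20 methyl 4'-oxo-3'-(propan-2-yl)spiro[pinane-2,1'-cyclopentane]-2'-carboxylate (ester on the bridgehead face; i-Pr on the methylene face)
Conditions: DBU (0.3 equiv), CH2Cl2, rt
Reagents that add atoms: none
Why: Base-mediated epimerisation through the ketone enolate should move the isopropyl group at Cb trans to the neighbouring ester (the thermodynamic 2,3-trans cyclopentanone), that is onto the methylene face as in the target, while the less acidic and more hindered Ca–H is not exchanged by the amidine.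

Step 12
Reactants: 20 trans keto ester
Product: 21 4'-(1,3-dithiolane) derivative of 20
Conditions: HSCH2CH2SH, BF3·OEt2, CH2Cl2, 0 °C to rt
Reagents that add atoms: ethane-1,2-dithiol SCCS
Why: Lewis acid-catalysed dithioketalisation of the cyclopentanone leaves the ester alone, and any enolisation at Cb only returns the trans isomer.

Step 13
Reactants: 21 dithiolane
Product: 22 methyl 3'-(propan-2-yl)spiro[pinane-2,1'-cyclopentane]-2'-carboxylate
Conditions: Raney Ni, EtOH, reflux
Reagents that add atoms: none
Why: Raney nickel desulfurisation (Mozingo reduction) replaces both C–S bonds by C–H under neutral conditions, which removes the Cc carbonyl and freezes the configuration at Cb.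

Step 14
Reactants: 22 spiro ester; 8 isobutyraldehyde
Product: 24 methyl 2'-(1-hydroxy-2-methylpropyl)-3'-(propan-2-yl)spiro[pinane-2,1'-cyclopentane]-2'-carboxylate, via lithium enolate 23 (not isolated)
Conditions: LiN(i-Pr)2, THF, −78 to −20 °C; then 8, −78 °C; AcOH, −78 °C
Reagents that add atoms: none
Why: Aldol addition of the lithium ester enolate, in which the planar enolate carbon Ca should be attacked on the bridgehead face, anti to the isopropyl group on the adjacent Cb, so that the quaternary stereocentre Ca is set with the new carbon (future Cj) on the bridgehead face and the ester (future Cf) on the methylene face.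

Step 15
Reactants: 24 hydroxy ester
Product: 25 methyl 2'-(2-methylpropanoyl)-3'-(propan-2-yl)spiro[pinane-2,1'-cyclopentane]-2'-carboxylate
Conditions: Dess–Martin periodinane, CH2Cl2, rt
Reagents that add atoms: none
Why: Dess–Martin oxidation of the secondary alcohol gives the β-keto ester, which cannot enolise at the quaternary Ca, and removes the undefined carbinol centre.

Step 16
Reactants: 25 keto ester; 26 propanal
Product: 28 methyl 2'-(3-hydroxy-2,2-dimethylpentanoyl)-3'-(propan-2-yl)spiro[pinane-2,1'-cyclopentane]-2'-carboxylate, via lithium enolate 27 (not isolated)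
Conditions: LiN(i-Pr)2, THF, −78 to 0 °C; then 26, −78 °C; AcOH, −78 °C
Reagents that add atoms: none
Why: Aldol addition of the only possible enolate (deprotonation of the isopropyl methine, Ca being quaternary) to an unhindered aldehyde creates the gem-dimethyl carbon Ci, the cold quench preventing retro-aldol reaction and lactonisation.

Step 17
Reactants: 28 hydroxy keto ester
Product: 29 methyl 2'-(2,2-dimethyl-3-oxopentanoyl)-3'-(propan-2-yl)spiro[pinane-2,1'-cyclopentane]-2'-carboxylate
Conditions: Dess–Martin periodinane, CH2Cl2, rt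
Reagents that add atoms: none
Why: Dess–Martin oxidation under non-basic conditions gives the diketo ester without retro-Claisen cleavage of the non-enolisable 1,3-dicarbonyl units.

Step 18
Reactants: 29 diketo ester
Product: 30 ring-A trione (Cf, Ch and Cj = C=O; Cg = CHMe; Ci = CMe2)
Conditions: KN(SiMe3)2 (2.2 equiv), THF, −78 to 0 °C; then aq. HCl
Reagents that add atoms: none
Why: Dieckmann-type Claisen condensation in which the only enolisable position (Cg, the CH2 of the ethyl ketone) attacks the ester carbonyl Cf in a 6-(enolendo)-exo-trig closure, the acidic cyclic trione being held as its enolate until work-up, which drives the reaction and protects the product from cleavage.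

Step 19
Reactants: 30 trione
Product: 31 target CNP0307059.1
Conditions: Me3SiCHN2, MeOH–toluene, 0 °C to rt
Reagents that add atoms: trimethylsilyldiazomethane C[Si](C)(C)C=[N+]=[N-]
Why: O-Methylation of the acidic enol with a diazoalkane should occur at the Ch oxygen, which is flanked only by methyl-bearing carbons, rather than at the Cf oxygen buried next to the spiro carbon Ca, giving the enol ether at Ch with the conjugated carbonyl at Cf as in the target.

**Compound list**

1 | (+)-β-pinene, (1R,5R)-6,6-dimethyl-2-methylidenebicyclo[3.1.1]heptane | C=C1CC[C@@H]2C[C@H]1C2(C)C | starting material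
2 | β-pinene ozonide (spiro-1,2,4-trioxolane, mixture at the spiro carbon) | C1OOC2(O1)CC[C@@H]3C[C@H]2C3(C)C | intermediate
3 | (−)-nopinone, (1S,5R)-6,6-dimethylbicyclo[3.1.1]heptan-2-one | O=C1CC[C@@H]2C[C@H]1C2(C)C | intermediate
4 | trimethyl phosphonoacetate | COC(=O)CP(=O)(OC)OC | starting material
5 | methyl nopinylideneacetate, methyl 2-(6,6-dimethylbicyclo[3.1.1]heptan-2-ylidene)acetate, E/Z mixture | COC(=O)C=C1CC[C@@H]2C[C@H]1C2(C)C | intermediate
6 | methyl 2-[(1R,2R,5R)-6,6-dimethylbicyclo[3.1.1]heptan-2-yl]acetate, methyl (cis-pinan-2-yl)acetate | COC(=O)C[C@H]1CC[C@@H]2C[C@H]1C2(C)C | intermediate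
7 | 2-[(1R,2R,5R)-6,6-dimethylbicyclo[3.1.1]heptan-2-yl]acetaldehyde | O=CC[C@H]1CC[C@@H]2C[C@H]1C2(C)C | intermediate
8 | isobutyraldehyde | CC(C)C=O | starting material
9 | nitromethane | C[N+](=O)[O-] | starting material
10 | 3-methyl-1-nitrobutan-2-ol (racemic) | CC(C)C(O)C[N+](=O)[O-] | intermediate
11 | 3-methyl-1-nitrobutan-2-yl methanesulfonate | CC(C)C(OS(C)(=O)=O)C[N+](=O)[O-] | intermediate
12 | (E)-3-methyl-1-nitrobut-1-ene | CC(C)/C=C/[N+](=O)[O-] | intermediate
13 | (2S,3S)-4-methyl-3-(nitromethyl)-2-(cis-pinan-2-yl)pentanal | O=C[C@H]([C@H](C(C)C)C[N+](=O)[O-])[C@H]1CC[C@@H]2C[C@H]1C2(C)C | intermediate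
14 | (2S,3S)-4-methyl-3-(nitromethyl)-2-(cis-pinan-2-yl)pentanoic acid | OC(=O)[C@H]([C@H](C(C)C)C[N+](=O)[O-])[C@H]1CC[C@@H]2C[C@H]1C2(C)C | intermediate
15 | methyl (2S,3S)-4-methyl-3-(nitromethyl)-2-(cis-pinan-2-yl)pentanoate | COC(=O)[C@H]([C@H](C(C)C)C[N+](=O)[O-])[C@H]1CC[C@@H]2C[C@H]1C2(C)C | intermediate
16 | (2S,3S)-4-methoxy-4-oxo-2-(propan-2-yl)-3-(cis-pinan-2-yl)butanoic acid | COC(=O)[C@H]([C@H](C(C)C)C(=O)O)[C@H]1CC[C@@H]2C[C@H]1C2(C)C | intermediate
17 | acid chloride of 16 | COC(=O)[C@H]([C@H](C(C)C)C(Cl)=O)[C@H]1CC[C@@H]2C[C@H]1C2(C)C | intermediate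
18 | methyl (2S,3S)-5-diazo-4-oxo-3-(propan-2-yl)-2-(cis-pinan-2-yl)pentanoate (key-step precursor) | COC(=O)[C@H]([C@H](C(C)C)C(=O)C=[N+]=[N-])[C@H]1CC[C@@H]2C[C@H]1C2(C)C | intermediate
19 | methyl 4'-oxo-3'-(propan-2-yl)spiro[pinane-2,1'-cyclopentane]-2'-carboxylate, ester and i-Pr on the bridgehead face (key-step product) | COC(=O)[C@@H]1[C@H](C(C)C)C(=O)C[C@@]12CC[C@@H]1C[C@H]2C1(C)C | intermediate
20 | methyl 4'-oxo-3'-(propan-2-yl)spiro[pinane-2,1'-cyclopentane]-2'-carboxylate, ester on the bridgehead face, i-Pr on the methylene face | COC(=O)[C@@H]1[C@@H](C(C)C)C(=O)C[C@@]12CC[C@@H]1C[C@H]2C1(C)C | intermediate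
21 | 4'-(1,3-dithiolane) derivative of 20 | COC(=O)[C@@H]1[C@@H](C(C)C)C3(SCCS3)C[C@@]12CC[C@@H]1C[C@H]2C1(C)C | intermediate
22 | methyl 3'-(propan-2-yl)spiro[pinane-2,1'-cyclopentane]-2'-carboxylate, ester on the bridgehead face, i-Pr on the methylene face | COC(=O)[C@@H]1[C@@H](C(C)C)CC[C@@]12CC[C@@H]1C[C@H]2C1(C)C | intermediate
23 | lithium enolate of 22 | [Li+].COC([O-])=C1[C@@H](C(C)C)CC[C@@]12CC[C@@H]1C[C@H]2C1(C)C | intermediate
24 | methyl 2'-(1-hydroxy-2-methylpropyl)-3'-(propan-2-yl)spiro[pinane-2,1'-cyclopentane]-2'-carboxylate, carbinol carbon on the bridgehead face, carbinol epimers | COC(=O)[C@@]1(C(O)C(C)C)[C@@H](C(C)C)CC[C@@]12CC[C@@H]1C[C@H]2C1(C)C | intermediate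
25 | methyl 2'-(2-methylpropanoyl)-3'-(propan-2-yl)spiro[pinane-2,1'-cyclopentane]-2'-carboxylate | COC(=O)[C@@]1(C(=O)C(C)C)[C@@H](C(C)C)CC[C@@]12CC[C@@H]1C[C@H]2C1(C)C | intermediate
26 | propanal | CCC=O | starting material
27 | lithium enolate of 25 | [Li+].COC(=O)[C@@]1(C([O-])=C(C)C)[C@@H](C(C)C)CC[C@@]12CC[C@@H]1C[C@H]2C1(C)C | intermediate
28 | methyl 2'-(3-hydroxy-2,2-dimethylpentanoyl)-3'-(propan-2-yl)spiro[pinane-2,1'-cyclopentane]-2'-carboxylate, carbinol epimers | COC(=O)[C@@]1(C(=O)C(C)(C)C(O)CC)[C@@H](C(C)C)CC[C@@]12CC[C@@H]1C[C@H]2C1(C)C | intermediate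
29 | methyl 2'-(2,2-dimethyl-3-oxopentanoyl)-3'-(propan-2-yl)spiro[pinane-2,1'-cyclopentane]-2'-carboxylate | COC(=O)[C@@]1(C(=O)C(C)(C)C(=O)CC)[C@@H](C(C)C)CC[C@@]12CC[C@@H]1C[C@H]2C1(C)C | intermediate
30 | ring-A trione (triketo form shown; Cg epimers and enols), Cj on the bridgehead face, Cf and i-Pr on the methylene face | CC1C(=O)[C@@]2(C(=O)C(C)(C)C1=O)[C@@H](C(C)C)CC[C@@]21CC[C@@H]2C[C@H]1C2(C)C | intermediate
31 | CNP0307059.1, the Ch methyl enol ether of 30 | COC1=C(C)C(=O)[C@@]2(C(=O)C1(C)C)[C@@H](C(C)C)CC[C@@]21CC[C@@H]2C[C@H]1C2(C)C | target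

**Step count**

Total steps: 19. Longest linear sequence: 18 steps (steps 1–4 and 6–19, from (+)-β-pinene); step 5 is a side branch.

**Steps most likely to fail, with fallbacks**

For step 10, the key step, the unstabilised carbenoid may be diverted before it reaches the crowded Ce–H bond, which is also inductively deactivated by the ester two bonds away. The diversions are capture at the ester carbonyl oxygen with ylide-derived decay, dimerisation, and insertion into an isopropyl methyl C–H bond. The fallback keeps the same Cd–Ce disconnection but uses an acceptor/acceptor carbenoid, which is more selective for tertiary C–H bonds and not prone to dimerisation. It sets out from acid 16. Activation with 1,1'-carbonyldiimidazole and decarboxylative C-acylation of the magnesium enolate of methyl malonate (KO2CCH2CO2Me, MgCl2, Et3N, THF) would give dimethyl 3-oxo-4-(propan-2-yl)-5-(cis-pinan-2-yl)hexanedioate F1. Diazo transfer (4-acetamidobenzenesulfonyl azide, Et3N, MeCN) would give dimethyl 2-diazo-3-oxo-4-(propan-2-yl)-5-(cis-pinan-2-yl)hexanedioate F2. Rh2(OAc)4 in CH2Cl2 at 40 °C should then insert Cd into Ce–H with retention to give dimethyl 4'-oxo-3'-(propan-2-yl)spiro[pinane-2,1'-cyclopentane]-2',5'-dicarboxylate F3. Krapcho dealkoxycarbonylation (NaCl, wet DMSO, 150 °C) should remove the extra ester at Cd and equilibrate Cb, and the route is rejoined at 20.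

For step 14, deprotonation at the congested Ca–H may be slow, the crowded aldolate may revert (retro-aldol), and facial discrimination at Ca may be insufficient, because the face anti to the isopropyl group is also the face under the pinane bridgehead. The fallback makes the Ca–Cj bond intramolecularly and sets out from 22. Reduction with i-Bu2AlH (CH2Cl2, −78 °C) would give 3'-(propan-2-yl)spiro[pinane-2,1'-cyclopentane]-2'-carbaldehyde F4. Methyl 2,2-dimethyl-3-oxopentanoate F5 (from methyl 3-oxopentanoate, MeI, K2CO3, acetone) is converted to its lithium enolate (LiN(i-Pr)2, THF, −78 °C) and added to F4 to give the hydroxy keto ester F6. Dess–Martin oxidation would give the β-diketone ester F7, in which the chain is attached to Ca through Cf. LiN(i-Pr)2 (3 equiv, THF–DMPU, −78 °C to rt) should form the dienolate, whose terminal carbon Ca acylates on the tethered ester carbonyl Cj in a six-membered Claisen closure, again anti to the isopropyl group. The route is rejoined at trione 30.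

For step 6, the enamine addition between a β-branched aldehyde and a β-branched nitroalkene may be sluggish, and long reaction times may erode the Ca configuration through enolisation of the product aldehyde. The fallback uses a covalently bound chiral auxiliary on a preformed metal enolate and sets out from ester 6. Saponification (LiOH, THF–H2O) would give (cis-pinan-2-yl)acetic acid F8. The pivaloyl mixed anhydride (t-BuCOCl, Et3N, THF, −20 °C) and lithiated (R)-4-benzyl-1,3-oxazolidin-2-one (n-BuLi) would give (R)-4-benzyl-3-[(cis-pinan-2-yl)acetyl]-1,3-oxazolidin-2-one F9. The chelated titanium enolate (TiCl4, i-Pr2NEt, CH2Cl2, −78 °C) should add to nitroalkene 12 on the face away from the benzyl group to give (R)-4-benzyl-3-[(2S)-4-methyl-3-(nitromethyl)-2-(cis-pinan-2-yl)pentanoyl]-1,3-oxazolidin-2-one F10, the Cb configuration being immaterial. Methanolysis (MeOMgBr, MeOH, 0 °C) releases the auxiliary and returns the route at ester 15, as a possible Cb mixture that converges at 20.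

**Further compounds**

F1 | step 10 | dimethyl 3-oxo-4-(propan-2-yl)-5-(cis-pinan-2-yl)hexanedioate | COC(=O)[C@H]([C@H](C(C)C)C(=O)CC(=O)OC)[C@H]1CC[C@@H]2C[C@H]1C2(C)C
F2 | step 10 | dimethyl 2-diazo-3-oxo-4-(propan-2-yl)-5-(cis-pinan-2-yl)hexanedioate | COC(=O)[C@H]([C@H](C(C)C)C(=O)C(=[N+]=[N-])C(=O)OC)[C@H]1CC[C@@H]2C[C@H]1C2(C)C
F3 | step 10 | dimethyl 4'-oxo-3'-(propan-2-yl)spiro[pinane-2,1'-cyclopentane]-2',5'-dicarboxylate | COC(=O)[C@@H]1[C@H](C(C)C)C(=O)C(C(=O)OC)[C@@]12CC[C@@H]1C[C@H]2C1(C)C
F4 | step 14 | 3'-(propan-2-yl)spiro[pinane-2,1'-cyclopentane]-2'-carbaldehyde | O=C[C@@H]1[C@@H](C(C)C)CC[C@@]12CC[C@@H]1C[C@H]2C1(C)C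
F5 | step 14 | methyl 2,2-dimethyl-3-oxopentanoate | CCC(=O)C(C)(C)C(=O)OC
F6 | step 14 | methyl 5-hydroxy-2,2,4-trimethyl-3-oxo-5-[3'-(propan-2-yl)spiro[pinane-2,1'-cyclopentan]-2'-yl]pentanoate | COC(=O)C(C)(C)C(=O)C(C)C(O)[C@@H]1[C@@H](C(C)C)CC[C@@]12CC[C@@H]1C[C@H]2C1(C)C
F7 | step 14 | methyl 2,2,4-trimethyl-3,5-dioxo-5-[3'-(propan-2-yl)spiro[pinane-2,1'-cyclopentan]-2'-yl]pentanoate | COC(=O)C(C)(C)C(=O)C(C)C(=O)[C@@H]1[C@@H](C(C)C)CC[C@@]12CC[C@@H]1C[C@H]2C1(C)C
F8 | step 6 | (cis-pinan-2-yl)acetic acid | OC(=O)C[C@H]1CC[C@@H]2C[C@H]1C2(C)C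
F9 | step 6 | (R)-4-benzyl-3-[(cis-pinan-2-yl)acetyl]-1,3-oxazolidin-2-one | O=C(C[C@H]1CC[C@@H]2C[C@H]1C2(C)C)N1[C@H](Cc2ccccc2)COC1=O
F10 | step 6 | (R)-4-benzyl-3-[(2S)-4-methyl-3-(nitromethyl)-2-(cis-pinan-2-yl)pentanoyl]-1,3-oxazolidin-2-one | O=C([C@H](C(C(C)C)C[N+](=O)[O-])[C@H]1CC[C@@H]2C[C@H]1C2(C)C)N1[C@H](Cc2ccccc2)COC1=O
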